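The ring is numbered C1 (ester-bearing alkene carbon), C2, C3, C4 (the R stereocentre) to C14; the side chain is C15–C20. The plan rests on cutting the C5–C6 bond: C6 is allylic to the C7=C8 trisubstituted alkene and C5 flanks C4. A nitro group on C5 serves twice. As nitromethane it is added enantioselectively to an enal, setting C4; as a nitronate it attacks a palladium allyl complex over C6–C7–C8, closing the 14-membered ring under neutral conditions that spare the C1=C2 enoate. The cyclisation precursor is an open-chain nitro enoate ending in an (E)-allylic methyl carbonate; radical denitration then leaves C5 as a methylene.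

Key step: step 14

Remark: compounds 1, 9 and 12 are taken as commercial, and 21 is carried as a mixture of epimers at the nitro-bearing C5, which step 15 removes.

Step 1
Reactants: 1 pent-4-yn-1-ol
Product: 3 ethyl (2E)-2-methylhept-2-en-6-ynoate, via pent-4-ynal 2 (not isolated)
Conditions: (COCl)2, DMSO, CH2Cl2, −78 °C; Et3N; then Ph3P=C(CH3)CO2Et, −78 °C to rt
Reagents that add atoms: ethyl 2-(triphenylphosphoranylidene)propanoate, CCOC(=O)C(C)=P(c1ccccc1)(c1ccccc1)c1ccccc1
Why: Swern oxidation gives the volatile aldehyde 2, which is trapped in the same flask by the ester-stabilised ylide in a Wittig olefination that should be strongly (E)-selective and so fixes the C7=C8 geometry with C6 as the ester carbon.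

Step 2
Reactants: 3 ethyl (2E)-2-methylhept-2-en-6-ynoate
Product: 4 (2E)-2-methylhept-2-en-6-yn-1-ol
Conditions: i-Bu2AlH (2.2 equiv), CH2Cl2, −78 °C; aq. potassium sodium tartrate
Reagents that add atoms: none
Why: 1,2-Reduction of the conjugated ester by the aluminium hydride should give the allylic alcohol without touching the alkyne or the alkene geometry.

Step 3
Reactants: 4 (2E)-2-methylhept-2-en-6-yn-1-ol
Product: 5 tert-butyldimethyl{[(2E)-2-methylhept-2-en-6-yn-1-yl]oxy}silane
Conditions: TBSCl, imidazole, DMF, rt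
Reagents that add atoms: tert-butyldimethylsilyl chloride, CC(C)(C)[Si](C)(C)Cl
Why: Silylation of the primary allylic alcohol gives an ether that should survive the organoaluminium, iodination, Wittig and Stille steps and keeps C6–O inert to palladium until step 13.

Step 4
Reactants: 5 tert-butyldimethyl{[(2E)-2-methylhept-2-en-6-yn-1-yl]oxy}silane
Product: 7 (3E,7E)-9-(tert-butyldimethylsilyloxy)-4,8-dimethylnona-3,7-dien-1-ol, via alkenyl(dimethyl)alane 6 (not isolated)
Conditions: AlMe3 (2 equiv), Cp2ZrCl2 (0.25 equiv), CH2Cl2, 0 °C to rt; volatiles removed; n-BuLi (1 equiv), hexane–THF, −78 °C; oxirane, −78 °C to rt; aq. NH4Cl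
Reagents that add atoms: trimethylaluminium, C[Al](C)C; oxirane, C1CO1
Why: Zirconium-catalysed carboalumination (Negishi carboalumination) adds methyl and aluminium syn across the terminal alkyne with methyl on the internal carbon, and the derived lithium alanate opens oxirane with retention, so the (E)-C11=C12 alkene and the C13–C14 unit arise in one flask.

Step 5
Reactants: 7 (3E,7E)-9-(tert-butyldimethylsilyloxy)-4,8-dimethylnona-3,7-dien-1-ol
Product: 8 tert-butyl{[(2E,6E)-9-iodo-2,6-dimethylnona-2,6-dien-1-yl]oxy}dimethylsilane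
Conditions: I2, PPh3, imidazole, CH2Cl2, 0 °C to rt
Reagents that add atoms: iodine, II
Why: Appel-type iodination activates the primary alcohol as an oxyphosphonium ion that iodide displaces by SN2, under conditions that leave the silyl ether and the alkenes alone.

Step 6
Reactants: 8 tert-butyl{[(2E,6E)-9-iodo-2,6-dimethylnona-2,6-dien-1-yl]oxy}dimethylsilane, 9 methyl (triphenylphosphoranylidene)acetate
Product: 11 methyl (5E,9E)-11-(tert-butyldimethylsilyloxy)-6,10-dimethyl-2-(triphenylphosphoranylidene)undeca-5,9-dienoate, via phosphonium iodide 10 (not isolated)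
Conditions: 9 (2.2 equiv), EtOAc, reflux; precipitated phosphonium salt filtered off
Reagents that add atoms: none
Why: SN2 C-alkylation of the ester-stabilised ylide by the unhindered primary iodide gives salt 10, which a second equivalent of 9 deprotonates (transylidation, driven by precipitation of the less soluble salt of 9) to the α-substituted stabilised ylide that carries C1, the ester and C6–C14.

Step 7
Reactants: 12 (2E)-pent-2-en-4-yn-1-ol
Product: 14 (2E,4E)-5-iodo-4-methylpenta-2,4-dien-1-ol, via dienyl(dimethyl)alane 13 (not isolated)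
Conditions: AlMe3 (3 equiv), Cp2ZrCl2 (0.5 equiv), CH2Cl2, 0 °C to rt; then I2, THF, −30 to 0 °C
Reagents that add atoms: trimethylaluminium, C[Al](C)C; iodine, II
Why: Negishi carboalumination of the conjugated enyne (the hydroxyl being masked in the flask as its aluminium alkoxide) places the C15 methyl syn to aluminium, and iodinolysis with retention should give the (E)-alkenyl iodide with iodine trans to the future C4.

Step 8
Reactants: 14 (2E,4E)-5-iodo-4-methylpenta-2,4-dien-1-ol
Product: 15 (2E,4E)-5-iodo-4-methylpenta-2,4-dienal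
Conditions: MnO2 (excess), CH2Cl2, rt, dark
Reagents that add atoms: none
Why: Manganese dioxide oxidises the dienylic alcohol selectively to the dienal without isomerising either alkene.

Step 9
Reactants: 15 (2E,4E)-5-iodo-4-methylpenta-2,4-dienal
Product: 16 (3R)-3-[(1E)-1-iodoprop-1-en-2-yl]-4-nitrobutanal
Conditions: CH3NO2 (5 equiv), (R)-2-[diphenyl(trimethylsilyloxy)methyl]pyrrolidine (10 mol%), PhCO2H (20 mol%), MeOH, rt
Reagents that add atoms: nitromethane, C[N+](=O)[O-]
Why: In this iminium-catalysed Michael addition the diphenyl(silyloxy)methyl group of the (R)-catalyst shields one face of the (E)-s-trans iminium ion, so nitromethane should add to the β-carbon from the open face and set C4 as R, and because the δ-carbon carries iodine and no ε-hydrogen is present the iminium cannot drain into a trienamine that would scramble the diene.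

Step 10
Reactants: 11 methyl (5E,9E)-11-(tert-butyldimethylsilyloxy)-6,10-dimethyl-2-(triphenylphosphoranylidene)undeca-5,9-dienoate, 16 (3R)-3-[(1E)-1-iodoprop-1-en-2-yl]-4-nitrobutanal
Product: 17 methyl (2E,5R)-2-[(3E,7E)-9-(tert-butyldimethylsilyloxy)-4,8-dimethylnona-3,7-dien-1-yl]-5-[(1E)-1-iodoprop-1-en-2-yl]-6-nitrohex-2-enoate
Conditions: toluene, rt to 50 °C
Reagents that add atoms: none
Why: Wittig olefination of the unhindered aldehyde with the α-alkyl ester-stabilised ylide should give the C1=C2 enoate with the ester trans to C3, and the ylide is too weak a base to ionise the nitromethyl group while C4, being β to the aldehyde, cannot epimerise.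

Step 11
Reactants: 17 methyl (2E,5R)-2-[(3E,7E)-9-(tert-butyldimethylsilyloxy)-4,8-dimethylnona-3,7-dien-1-yl]-5-[(1E)-1-iodoprop-1-en-2-yl]-6-nitrohex-2-enoate
Product: 18 methyl (2E,5R)-2-[(3E,7E)-9-(tert-butyldimethylsilyloxy)-4,8-dimethylnona-3,7-dien-1-yl]-5-[(2E)-6-methylhepta-2,5-dien-2-yl]-6-nitrohex-2-enoate
Conditions: prenyl-SnBu3 (1.5 equiv), Pd2(dba)3 (5 mol%), AsPh3 (20 mol%), NMP, rt to 40 °C
Reagents that add atoms: tributyl(3-methylbut-2-en-1-yl)stannane, CCCC[Sn](CCCC)(CCCC)CC=C(C)C
Why: In this Stille coupling zerovalent palladium inserts into the alkenyl iodide with retention and reductive elimination at the less substituted allyl terminus should give the linear prenyl 1,4-diene, while the neutral conditions leave the nitromethyl group un-ionised and the late timing means the skipped diene is never conjugated to an electron-withdrawing group.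

Step 12
Reactants: 18 methyl (2E,5R)-2-[(3E,7E)-9-(tert-butyldimethylsilyloxy)-4,8-dimethylnona-3,7-dien-1-yl]-5-[(2E)-6-methylhepta-2,5-dien-2-yl]-6-nitrohex-2-enoate
Product: 19 methyl (2E,5R)-2-[(3E,7E)-9-hydroxy-4,8-dimethylnona-3,7-dien-1-yl]-5-[(2E)-6-methylhepta-2,5-dien-2-yl]-6-nitrohex-2-enoate
Conditions: HF·pyridine, pyridine, THF, 0 °C to rt
Reagents that add atoms: none
Why: Buffered fluoride cleaves the primary allylic silyl ether under mildly acidic conditions that do not generate the nitronate or touch the enoate.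

Step 13
Reactants: 19 methyl (2E,5R)-2-[(3E,7E)-9-hydroxy-4,8-dimethylnona-3,7-dien-1-yl]-5-[(2E)-6-methylhepta-2,5-dien-2-yl]-6-nitrohex-2-enoate
Product: 20 methyl (2E,5R)-2-{(3E,7E)-9-[(methoxycarbonyl)oxy]-4,8-dimethylnona-3,7-dien-1-yl}-5-[(2E)-6-methylhepta-2,5-dien-2-yl]-6-nitrohex-2-enoate
Conditions: ClCO2Me, pyridine, CH2Cl2, 0 °C
Reagents that add atoms: methyl chloroformate, COC(=O)Cl
Why: Acylation of the primary allylic alcohol installs the carbonate that later serves as leaving group and internal base, pyridine being too weak to ionise the nitromethyl group.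

Step 14
Reactants: 20 methyl (2E,5R)-2-{(3E,7E)-9-[(methoxycarbonyl)oxy]-4,8-dimethylnona-3,7-dien-1-yl}-5-[(2E)-6-methylhepta-2,5-dien-2-yl]-6-nitrohex-2-enoate
Product: 21 methyl (1E,4R,7E,11E)-7,11-dimethyl-4-[(2E)-6-methylhepta-2,5-dien-2-yl]-5-nitrocyclotetradeca-1,7,11-triene-1-carboxylate
Conditions: Pd(PPh3)4 (10 mol%), THF, 65 °C, syringe-pump addition of 20 to a final concentration of about 1 mM
Reagents that add atoms: none
Why: Zerovalent palladium ionises the (E)-allylic carbonate with loss of CO2 to a syn η3-allyl complex over C6–C7–C8 and a methoxide that deprotonates the nitromethyl group, and the nitronate carbon C5 then attacks the unsubstituted terminus C6 from the face opposite palladium (Tsuji–Trost allylic alkylation of a nitroalkane under neutral carbonate conditions, the closest precedents being palladium-templated macrocyclisations of stabilised carbanions onto allylic esters). The ring closed is the 14-membered carbocycle with the whole allyl unit inside the ring (endo mode); closure at C8 would give a 12-membered ring with an exocyclic isopropenyl group and is disfavoured because a soft nucleophile with PPh3 ligands attacks the less substituted terminus. The only new stereocentre is the nitro-bearing C5, formed without control as a mixture of epimers, which is harmless because step 15 removes it, and C4 is not touched. The step needs C- over O-allylation of the nitronate (O-allyl nitronates re-ionise, so C–C bond formation is the productive sink), retention of the (E)-C7=C8 geometry (the syn complex from the (E)-carbonate should be trapped before syn–anti exchange) and cyclisation over oligomerisation (slow addition at high dilution). The medium stays neutral, so the C1=C2 enoate, whose γ-hydrogens are far less acidic than the nitromethyl group, is neither deprotonated nor attacked.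

Step 15
Reactants: 21 methyl (1E,4R,7E,11E)-7,11-dimethyl-4-[(2E)-6-methylhepta-2,5-dien-2-yl]-5-nitrocyclotetradeca-1,7,11-triene-1-carboxylate
Product: 22 methyl (1E,4R,7E,11E)-7,11-dimethyl-4-[(2E)-6-methylhepta-2,5-dien-2-yl]cyclotetradeca-1,7,11-triene-1-carboxylate
Conditions: Bu3SnH (5 equiv), AIBN (0.5 equiv, in portions), toluene, 110 °C
Reagents that add atoms: none
Why: In this radical denitration the stannyl radical adds to a nitro oxygen, the C5–N bond fragments to a secondary radical that tributyltin hydride reduces, no alkene is placed for a five- or six-membered ring closure from C5, and both C5 epimers converge on the same methylene.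

Compound list
1 | pent-4-yn-1-ol | C#CCCCO | starting material
2 | pent-4-ynal | C#CCCC=O | intermediate
3 | ethyl (2E)-2-methylhept-2-en-6-ynoate | CCOC(=O)/C(C)=C/CCC#C | intermediate
4 | (2E)-2-methylhept-2-en-6-yn-1-ol | OC/C(C)=C/CCC#C | intermediate
5 | tert-butyldimethyl{[(2E)-2-methylhept-2-en-6-yn-1-yl]oxy}silane | CC(C)(C)[Si](C)(C)OC/C(C)=C/CCC#C | intermediate
6 | [(1E,5E)-7-(tert-butyldimethylsilyloxy)-2,6-dimethylhepta-1,5-dien-1-yl]dimethylalane | C[Al](C)/C=C(\C)CC/C=C(\C)CO[Si](C)(C)C(C)(C)C | intermediate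
7 | (3E,7E)-9-(tert-butyldimethylsilyloxy)-4,8-dimethylnona-3,7-dien-1-ol | OCC/C=C(\C)CC/C=C(\C)CO[Si](C)(C)C(C)(C)C | intermediate
8 | tert-butyl{[(2E,6E)-9-iodo-2,6-dimethylnona-2,6-dien-1-yl]oxy}dimethylsilane | ICC/C=C(\C)CC/C=C(\C)CO[Si](C)(C)C(C)(C)C | intermediate
9 | methyl (triphenylphosphoranylidene)acetate | COC(=O)C=P(c1ccccc1)(c1ccccc1)c1ccccc1 | starting material
10 | [(5E,9E)-11-(tert-butyldimethylsilyloxy)-1-methoxy-6,10-dimethyl-1-oxoundeca-5,9-dien-2-yl]triphenylphosphonium iodide | COC(=O)C(CC/C=C(\C)CC/C=C(\C)CO[Si](C)(C)C(C)(C)C)[P+](c1ccccc1)(c1ccccc1)c1ccccc1.[I-] | intermediate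
11 | methyl (5E,9E)-11-(tert-butyldimethylsilyloxy)-6,10-dimethyl-2-(triphenylphosphoranylidene)undeca-5,9-dienoate | COC(=O)C(CC/C=C(\C)CC/C=C(\C)CO[Si](C)(C)C(C)(C)C)=P(c1ccccc1)(c1ccccc1)c1ccccc1 | intermediate
12 | (2E)-pent-2-en-4-yn-1-ol | OC/C=C/C#C | starting material
13 | dimethylaluminium alkoxide of [(1E,3E)-5-hydroxy-2-methylpenta-1,3-dien-1-yl]dimethylalane | C[Al](C)OC/C=C/C(C)=C/[Al](C)C | intermediate
14 | (2E,4E)-5-iodo-4-methylpenta-2,4-dien-1-ol | OC/C=C/C(C)=C/I | intermediate
15 | (2E,4E)-5-iodo-4-methylpenta-2,4-dienal | O=C/C=C/C(C)=C/I | intermediate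
16 | (3R)-3-[(1E)-1-iodoprop-1-en-2-yl]-4-nitrobutanal | O=CC[C@H](/C(C)=C/I)C[N+](=O)[O-] | intermediate
17 | methyl (2E,5R)-2-[(3E,7E)-9-(tert-butyldimethylsilyloxy)-4,8-dimethylnona-3,7-dien-1-yl]-5-[(1E)-1-iodoprop-1-en-2-yl]-6-nitrohex-2-enoate | COC(=O)/C(=C/C[C@H](/C(C)=C/I)C[N+](=O)[O-])CC/C=C(\C)CC/C=C(\C)CO[Si](C)(C)C(C)(C)C | intermediate
18 | methyl (2E,5R)-2-[(3E,7E)-9-(tert-butyldimethylsilyloxy)-4,8-dimethylnona-3,7-dien-1-yl]-5-[(2E)-6-methylhepta-2,5-dien-2-yl]-6-nitrohex-2-enoate | COC(=O)/C(=C/C[C@H](/C(C)=C/CC=C(C)C)C[N+](=O)[O-])CC/C=C(\C)CC/C=C(\C)CO[Si](C)(C)C(C)(C)C | intermediate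
19 | methyl (2E,5R)-2-[(3E,7E)-9-hydroxy-4,8-dimethylnona-3,7-dien-1-yl]-5-[(2E)-6-methylhepta-2,5-dien-2-yl]-6-nitrohex-2-enoate | COC(=O)/C(=C/C[C@H](/C(C)=C/CC=C(C)C)C[N+](=O)[O-])CC/C=C(\C)CC/C=C(\C)CO | intermediate
20 | methyl (2E,5R)-2-{(3E,7E)-9-[(methoxycarbonyl)oxy]-4,8-dimethylnona-3,7-dien-1-yl}-5-[(2E)-6-methylhepta-2,5-dien-2-yl]-6-nitrohex-2-enoate | COC(=O)/C(=C/C[C@H](/C(C)=C/CC=C(C)C)C[N+](=O)[O-])CC/C=C(\C)CC/C=C(\C)COC(=O)OC | intermediate
21 | methyl (1E,4R,7E,11E)-7,11-dimethyl-4-[(2E)-6-methylhepta-2,5-dien-2-yl]-5-nitrocyclotetradeca-1,7,11-triene-1-carboxylate (both C5 epimers) | COC(=O)/C1=C/C[C@H](/C(C)=C/CC=C(C)C)C([N+](=O)[O-])C/C(C)=C/CC/C(C)=C/CC1 | intermediate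
22 | methyl (1E,4R,7E,11E)-7,11-dimethyl-4-[(2E)-6-methylhepta-2,5-dien-2-yl]cyclotetradeca-1,7,11-triene-1-carboxylate | COC(=O)/C1=C/C[C@H](/C(C)=C/CC=C(C)C)CC/C(C)=C/CC/C(C)=C/CC1 | target

Total steps: 15. Longest linear sequence: 12 (steps 1–6, then 10–15).

Steps most likely to fail

1. Step 14. Intermolecular allylation (oligomerisation), β-hydride elimination of the allyl complex to a 1,3-diene, or attack at C8 may outrun the 14-membered closure. The fallback closes the same C5–C6 bond by a nitro-aldol reaction. It sets out from alcohol 19: oxidation with MnO2 (CH2Cl2, rt) should give the seco enal F1. An intramolecular Henry reaction (catalytic tetramethylguanidine, THF, high dilution) would join C5 to the aldehyde carbon C6 and give the macrocyclic nitro alcohol F2. Mesylation with elimination (MsCl, Et3N, CH2Cl2) would give the macrocyclic nitrodiene F3. Conjugate reduction with NaBH4 (THF–MeOH, 0 °C), which delivers hydride to C6, would come back to the route at 21.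

2. Step 15. Fragmentation of the unactivated secondary nitroalkane may be slow, so that hydrostannation of the enoate or radical isomerisation of the skipped diene takes over. The fallback replaces the tin radical chain by reduction and deamination. It sets out from 21: Zn dust in AcOH–THF should reduce the nitro group to the macrocyclic amine F4. Hydrodeamination with the anomeric amide N-(benzyloxy)-N-(pivaloyloxy)-4-(trifluoromethyl)benzamide (MeCN, 45 °C), which runs through an isodiazene and loses N2, would come back to the route at 22.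

3. Step 11. The prenyl group may be transferred through its tertiary terminus (reverse-prenyl product), or a palladium hydride may move the 1,4-diene into conjugation. The fallback builds the prenyl terminus by metathesis. It sets out from 17: Stille coupling with allyltributylstannane (Pd2(dba)3, AsPh3, NMP), whose two allyl termini are equivalent, should give the allyl diene F5. Cross-metathesis of its terminal vinyl group with 2-methylbut-2-ene (second-generation Grubbs catalyst, CH2Cl2, 40 °C) would come back to the route at 18.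

Further compounds
F1 | step 14 | seco enal, methyl (2E,5R)-2-[(3E,7E)-4,8-dimethyl-9-oxonona-3,7-dien-1-yl]-5-[(2E)-6-methylhepta-2,5-dien-2-yl]-6-nitrohex-2-enoate | COC(=O)/C(=C/C[C@H](/C(C)=C/CC=C(C)C)C[N+](=O)[O-])CC/C=C(\C)CC/C=C(\C)C=O
F2 | step 14 | macrocyclic nitro alcohol, methyl (1E,4R,7E,11E)-6-hydroxy-7,11-dimethyl-4-[(2E)-6-methylhepta-2,5-dien-2-yl]-5-nitrocyclotetradeca-1,7,11-triene-1-carboxylate | COC(=O)/C1=C/C[C@H](/C(C)=C/CC=C(C)C)C([N+](=O)[O-])C(O)/C(C)=C/CC/C(C)=C/CC1
F3 | step 14 | macrocyclic nitrodiene, methyl (1E,4R,7E,11E)-7,11-dimethyl-4-[(2E)-6-methylhepta-2,5-dien-2-yl]-5-nitrocyclotetradeca-1,5,7,11-tetraene-1-carboxylate | COC(=O)/C1=C/C[C@H](/C(C)=C/CC=C(C)C)C([N+](=O)[O-])=C/C(C)=C/CC/C(C)=C/CC1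
F4 | step 15 | macrocyclic amine, methyl (1E,4R,7E,11E)-5-amino-7,11-dimethyl-4-[(2E)-6-methylhepta-2,5-dien-2-yl]cyclotetradeca-1,7,11-triene-1-carboxylate | COC(=O)/C1=C/C[C@H](/C(C)=C/CC=C(C)C)C(N)C/C(C)=C/CC/C(C)=C/CC1
F5 | step 11 | allyl diene, methyl (2E,5R)-2-[(3E,7E)-9-(tert-butyldimethylsilyloxy)-4,8-dimethylnona-3,7-dien-1-yl]-5-[(2E)-hexa-2,5-dien-2-yl]-6-nitrohex-2-enoate | COC(=O)/C(=C/C[C@H](/C(C)=C/CC=C)C[N+](=O)[O-])CC/C=C(\C)CC/C=C(\C)CO[Si](C)(C)C(C)(C)C
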